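**Plan**

- Retrosynthesis (1-benzofuran-2-one numbering): first the primary silyl ether and the C4 ester; then the three bonds of a [2+2+1] (ring-fusion bond C3a–C7a, C3–C2, C2–O1) back to an allenyl aldehyde and CO; the allene to a terminal alkyne and CH2O; the alkyne–carbonyl bond to a Weinreb amide; the C6–C7 bond to a (Z)-enol triflate of a β-keto amide made from (S)-citronellic acid.
- Forward: the chain is built first (citronellic acid → β-keto amide → (Z)-enol triflate → Negishi coupling → ynone → allene). One step then closes the cyclohexene ring and the lactone ring together, and C4 is adjusted and acylated last.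
- Enabling feature: the α-methylene-γ-butyrolactone cis-fused to the cyclohexene has the lactone oxygen on C7a and the 1-carboxyvinyl unit on C3a, so the fusion bond is the C–C bond of an aldehyde/allene/CO cyclocarbonylation. The Z-tetrasubstituted C5=C6 alkene holds the aldehyde arm and the allene arm on the same side.
- Stereochemistry: the side-chain center comes from (S)-citronellic acid and the acyl center from (R)-2-methylbutanoic acid. A Corey–Bakshi–Shibata reduction sets a relay carbinol (4S) that steers C3a/C7a (cis to each other through the metallacycle, anti to the silyl ether).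
- C4 is then turned into 4R by oxidation and Luche reduction from the convex face.

Key step: step 12

Remark: (S)-citronellic acid, (R)-2-methylbutanoic acid, (1,3-dioxolan-2-ylmethyl)zinc bromide and ethynylmagnesium bromide are taken as commercial; the acyl stereocenter of the given structure is read as R; ring locants follow 1-benzofuran-2-one numbering (O1, C2, C3, C3a, C4–C7, C7a).

**Route**

Step 1
Reactants: 1 (S)-citronellic acid; 2 N,O-dimethylhydroxylamine hydrochloride
Product: 4 (3S)-N-methoxy-N,3,7-trimethyloct-6-enamide, via acyl imidazolide 3 (not isolated)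
Conditions: 1,1'-carbonyldiimidazole, CH2Cl2, rt; then 2, rt
Reagents that add atoms: none
Why: Acyl imidazolide formation followed by aminolysis (Weinreb amide synthesis) should proceed without touching the β-stereocenter.

Step 2
Reactants: 4 (3S)-N-methoxy-N,3,7-trimethyloct-6-enamide
Product: 6 (3S)-6-hydroxy-N-methoxy-N,3-dimethylhexanamide, via aldehyde 5 (not isolated)
Conditions: O3, CH2Cl2/MeOH, −78 °C; then NaBH4, −78 °C to rt
Reagents that add atoms: ozone, [O-][O+]=O
Why: Ozonolysis cleaves the only alkene and the reductive NaBH4 work-up takes the aldehyde to the alcohol, while the Weinreb amide is inert to borohydride.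

Step 3
Reactants: 6 (3S)-6-hydroxy-N-methoxy-N,3-dimethylhexanamide
Product: 7 (3S)-6-[(tert-butyldiphenylsilyl)oxy]-N-methoxy-N,3-dimethylhexanamide
Conditions: TBDPSCl, imidazole, CH2Cl2, 0 °C to rt
Reagents that add atoms: tert-butyl(chloro)diphenylsilane, CC(C)(C)[Si](Cl)(c1ccccc1)c1ccccc1
Why: Standard silylation of the primary alcohol gives a robust ether that should survive the later base, organometallic and mild acid steps.

Step 4
Reactants: 7 (3S)-6-[(tert-butyldiphenylsilyl)oxy]-N-methoxy-N,3-dimethylhexanamide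
Product: 8 (3S)-2-acetyl-6-[(tert-butyldiphenylsilyl)oxy]-N-methoxy-N,3-dimethylhexanamide (both C2 epimers)
Conditions: LDA (2.05 equiv), THF, −78 °C; then acetyl chloride (1.0 equiv, slow addition), −78 °C; 1 M HCl quench
Reagents that add atoms: acetyl chloride, CC(=O)Cl
Why: Crossed Claisen C-acylation of the amide lithium enolate (the second equivalent of base takes up the more acidic product) should give the β-keto amide; the new C2 center becomes sp2 in the next step.

Step 5
Reactants: 8 (3S)-2-acetyl-6-[(tert-butyldiphenylsilyl)oxy]-N-methoxy-N,3-dimethylhexanamide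
Product: 9 (2Z,4S)-7-[(tert-butyldiphenylsilyl)oxy]-3-[methoxy(methyl)carbamoyl]-4-methylhept-2-en-2-yl trifluoromethanesulfonate
Conditions: NaH, THF, 0 °C; then PhNTf2, 0 °C to rt
Reagents that add atoms: N-phenylbis(trifluoromethanesulfonimide), O=S(=O)(N(c1ccccc1)S(=O)(=O)C(F)(F)F)C(F)(F)F
Why: The sodium enolate is held in the chelated Z form between the ketone and amide oxygens and O-sulfonylation keeps this geometry, so the triflate should end cis to the amide carbonyl (stereoselective enol triflate formation from a β-dicarbonyl compound).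

Step 6
Reactants: 9 (2Z,4S)-7-[(tert-butyldiphenylsilyl)oxy]-3-[methoxy(methyl)carbamoyl]-4-methylhept-2-en-2-yl trifluoromethanesulfonate; 10 (1,3-dioxolan-2-ylmethyl)zinc bromide
Product: 11 (2Z)-4-(1,3-dioxolan-2-yl)-N-methoxy-N,3-dimethyl-2-[(2S)-5-[(tert-butyldiphenylsilyl)oxy]pentan-2-yl]but-2-enamide
Conditions: Pd(PPh3)4 (5 mol%), THF, 50 °C
Reagents that add atoms: none
Why: Negishi coupling of the vinyl triflate with the alkylzinc reagent goes with retention of alkene geometry and so fixes the tetrasubstituted Z-alkene with the masked aldehyde arm cis to the amide.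

Step 7
Reactants: 11 (2Z)-4-(1,3-dioxolan-2-yl)-N-methoxy-N,3-dimethyl-2-[(2S)-5-[(tert-butyldiphenylsilyl)oxy]pentan-2-yl]but-2-enamide; 12 ethynylmagnesium bromide
Product: 13 (4Z)-6-(1,3-dioxolan-2-yl)-5-methyl-4-[(2S)-5-[(tert-butyldiphenylsilyl)oxy]pentan-2-yl]hex-4-en-1-yn-3-one
Conditions: THF, 0 °C to rt; mixture poured into cold aq. NaHSO4
Reagents that add atoms: none
Why: Weinreb ketone synthesis: the magnesium chelate of the tetrahedral adduct stops at the ketone stage, and the acidic inverse quench keeps the freed amine from adding to the ynone.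

Step 8
Reactants: 13 (4Z)-6-(1,3-dioxolan-2-yl)-5-methyl-4-[(2S)-5-[(tert-butyldiphenylsilyl)oxy]pentan-2-yl]hex-4-en-1-yn-3-one
Product: 14 (3S,4Z)-6-(1,3-dioxolan-2-yl)-5-methyl-4-[(2S)-5-[(tert-butyldiphenylsilyl)oxy]pentan-2-yl]hex-4-en-1-yn-3-ol
Conditions: (3aR)-1-methyl-3,3-diphenyltetrahydro-1H,3H-pyrrolo[1,2-c][1,3,2]oxazaborole (20 mol%), catecholborane, CH2Cl2/toluene, −78 °C
Reagents that add atoms: none
Why: Corey–Bakshi–Shibata reduction: the ketone binds the catalyst with the bulky tetrasubstituted alkenyl group as the large and the ethynyl group as the small substituent, so the R catalyst should deliver hydride to give the 3S carbinol.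

Step 9
Reactants: 14 (3S,4Z)-6-(1,3-dioxolan-2-yl)-5-methyl-4-[(2S)-5-[(tert-butyldiphenylsilyl)oxy]pentan-2-yl]hex-4-en-1-yn-3-ol
Product: 15 (3S,4Z)-3-[(tert-butyldimethylsilyl)oxy]-6-(1,3-dioxolan-2-yl)-5-methyl-4-[(2S)-5-[(tert-butyldiphenylsilyl)oxy]pentan-2-yl]hex-4-en-1-yne
Conditions: TBSCl, imidazole, 4-(dimethylamino)pyridine (cat.), DMF, rt to 40 °C
Reagents that add atoms: tert-butyl(chloro)dimethylsilane, CC(C)(C)[Si](C)(C)Cl
Why: Silylation of the propargylic alcohol under basic conditions leaves the acetal intact and gives the bulky ether that later directs the ring closure.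

Step 10
Reactants: 15 (3S,4Z)-3-[(tert-butyldimethylsilyl)oxy]-6-(1,3-dioxolan-2-yl)-5-methyl-4-[(2S)-5-[(tert-butyldiphenylsilyl)oxy]pentan-2-yl]hex-4-en-1-yne
Product: 17 2-[(2Z,4S)-4-[(tert-butyldimethylsilyl)oxy]-2-methyl-3-[(2S)-5-[(tert-butyldiphenylsilyl)oxy]pentan-2-yl]hepta-2,5,6-trien-1-yl]-1,3-dioxolane, via propargylic amine 16 (not isolated)
Conditions: (CH2O)n, CuBr (0.5 equiv), iPr2NH, 1,4-dioxane, reflux
Reagents that add atoms: formaldehyde (from paraformaldehyde), C=O
Why: Crabbé homologation: the copper-promoted Mannich reaction gives the propargylic amine, which fragments by 1,5-hydride transfer to the terminal allene without touching the carbinol center.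

Step 11
Reactants: 17 2-[(2Z,4S)-4-[(tert-butyldimethylsilyl)oxy]-2-methyl-3-[(2S)-5-[(tert-butyldiphenylsilyl)oxy]pentan-2-yl]hepta-2,5,6-trien-1-yl]-1,3-dioxolane
Product: 18 (3Z,5S)-5-[(tert-butyldimethylsilyl)oxy]-3-methyl-4-[(2S)-5-[(tert-butyldiphenylsilyl)oxy]pentan-2-yl]octa-3,6,7-trienal
Conditions: pyridinium p-toluenesulfonate (cat.), acetone/H2O (10:1), 45 °C; used crude at once
Reagents that add atoms: water, O
Why: Mild acid-catalysed acetal hydrolysis should free the aldehyde without cleaving the silyl ethers; the β,γ-unsaturated aldehyde is carried on at once so that the alkene does not move into conjugation.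

Step 12
Reactants: 18 (3Z,5S)-5-[(tert-butyldimethylsilyl)oxy]-3-methyl-4-[(2S)-5-[(tert-butyldiphenylsilyl)oxy]pentan-2-yl]octa-3,6,7-trienal
Product: 19 (3aR,4S,7aR)-4-[(tert-butyldimethylsilyl)oxy]-5-[(2S)-5-[(tert-butyldiphenylsilyl)oxy]pentan-2-yl]-6-methyl-3-methylidene-3a,4,7,7a-tetrahydro-1-benzofuran-2(3H)-one
Conditions: Ru3(CO)12 (5 mol%), CO (20 atm), 1,4-dioxane, 120 °C
Reagents that add atoms: carbon monoxide, [C-]#[O+]
Why: Zerovalent ruthenium binds the aldehyde C=O and the internal π bond of the allene and couples them oxidatively to an oxaruthenacyclopentane, which makes the C3a–C7a bond and closes the cyclohexene ring; CO insertion into the Ru–C bond and C–O reductive elimination then close the lactone and leave the distal allene carbon as the exocyclic methylene. The closest known reaction type is the hetero-Pauson–Khand cyclocarbonylation of allenyl aldehydes to bicyclic α-methylene-γ-butyrolactones. The carbocycle closes in a 6-exo-trig mode at both reacting carbons (the central allene carbon and the carbonyl oxygen stay outside the ring), with the two arms held in reach by the Z-tetrasubstituted alkene, and the five-membered lactone closes by the [2+2+1] carbonylation. C3a and C7a should arise cis to each other because both belong to the five-membered metallacycle fused to the new ring. Their absolute sense is set by the C4 silyl ether, which sits pseudoaxial to avoid A(1,2) strain with the C5 side chain, so the bulky metallacycle should form on the opposite face (C3a–C3 bond anti to the silyloxy group). The step needs the internal and not the terminal allene π bond to react (a six- instead of a seven-membered ring secures this) and needs cyclization to outrun isomerization or decarbonylation of the β,γ-unsaturated aldehyde, which the CO pressure and the preorganized tether should favor.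

Step 13
Reactants: 19 (3aR,4S,7aR)-4-[(tert-butyldimethylsilyl)oxy]-5-[(2S)-5-[(tert-butyldiphenylsilyl)oxy]pentan-2-yl]-6-methyl-3-methylidene-3a,4,7,7a-tetrahydro-1-benzofuran-2(3H)-one
Product: 20 (3aS,4S,7aR)-4-hydroxy-5-[(2S)-5-[(tert-butyldiphenylsilyl)oxy]pentan-2-yl]-6-methyl-3-methylidene-3a,4,7,7a-tetrahydro-1-benzofuran-2(3H)-one
Conditions: HF·pyridine, pyridine/THF, 0 °C to rt
Reagents that add atoms: none
Why: Under HF·pyridine the secondary tert-butyldimethylsilyl ether should be cleaved well before the primary tert-butyldiphenylsilyl ether (selective desilylation).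

Step 14
Reactants: 20 (3aS,4S,7aR)-4-hydroxy-5-[(2S)-5-[(tert-butyldiphenylsilyl)oxy]pentan-2-yl]-6-methyl-3-methylidene-3a,4,7,7a-tetrahydro-1-benzofuran-2(3H)-one
Product: 21 (3aR,7aR)-5-[(2S)-5-[(tert-butyldiphenylsilyl)oxy]pentan-2-yl]-6-methyl-3-methylidene-3,3a,7,7a-tetrahydro-1-benzofuran-2,4-dione
Conditions: Dess–Martin periodinane, NaHCO3, CH2Cl2, 0 °C; used crude
Reagents that add atoms: none
Why: Dess–Martin oxidation under buffered, non-basic conditions should give the enone without β-elimination of the lactone oxygen or migration of the exocyclic alkene.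

Step 15
Reactants: 21 (3aR,7aR)-5-[(2S)-5-[(tert-butyldiphenylsilyl)oxy]pentan-2-yl]-6-methyl-3-methylidene-3,3a,7,7a-tetrahydro-1-benzofuran-2,4-dione
Product: 22 (3aS,4R,7aR)-4-hydroxy-5-[(2S)-5-[(tert-butyldiphenylsilyl)oxy]pentan-2-yl]-6-methyl-3-methylidene-3a,4,7,7a-tetrahydro-1-benzofuran-2(3H)-one
Conditions: NaBH4, CeCl3·7H2O, MeOH, −78 °C
Reagents that add atoms: none
Why: Luche reduction (1,2-selective, so the α-methylene lactone is left alone): hydride should add to the ketone from the convex face of the cis-fused bicycle, anti to the lactone ring, which places the new hydroxyl cis to the lactone and sets 4R.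

Step 16
Reactants: 22 (3aS,4R,7aR)-4-hydroxy-5-[(2S)-5-[(tert-butyldiphenylsilyl)oxy]pentan-2-yl]-6-methyl-3-methylidene-3a,4,7,7a-tetrahydro-1-benzofuran-2(3H)-one; 23 (2R)-2-methylbutanoic acid
Product: 24 (3aR,4R,7aR)-5-[(2S)-5-[(tert-butyldiphenylsilyl)oxy]pentan-2-yl]-6-methyl-3-methylidene-2-oxo-2,3,3a,4,7,7a-hexahydro-1-benzofuran-4-yl (2R)-2-methylbutanoate
Conditions: DCC, 4-(dimethylamino)pyridine (cat.), CH2Cl2, 0 °C to rt
Reagents that add atoms: none
Why: Steglich esterification of the hindered allylic alcohol with the enantiopure acid; a low loading of the acyl-transfer catalyst at 0 °C limits epimerization of the α-stereocenter of the acid.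

Step 17
Reactants: 24 (3aR,4R,7aR)-5-[(2S)-5-[(tert-butyldiphenylsilyl)oxy]pentan-2-yl]-6-methyl-3-methylidene-2-oxo-2,3,3a,4,7,7a-hexahydro-1-benzofuran-4-yl (2R)-2-methylbutanoate
Product: 25 (3aR,4R,7aR)-5-[(2S)-5-hydroxypentan-2-yl]-6-methyl-3-methylidene-2-oxo-2,3,3a,4,7,7a-hexahydro-1-benzofuran-4-yl (2R)-2-methylbutanoate
Conditions: TBAF, AcOH (1:1), THF, 0 °C to rt
Reagents that add atoms: none
Why: Fluoride cleavage of the primary silyl ether, buffered with acetic acid so that the α-methylene lactone and the ester are not attacked.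

**Compound list**

1 | (3S)-3,7-dimethyloct-6-enoic acid, (S)-citronellic acid | OC(=O)C[C@@H](C)CCC=C(C)C | starting material
2 | N,O-dimethylhydroxylamine hydrochloride | CNOC.Cl | starting material
3 | (3S)-1-(1H-imidazol-1-yl)-3,7-dimethyloct-6-en-1-one (acyl imidazolide) | O=C(C[C@@H](C)CCC=C(C)C)n1ccnc1 | intermediate
4 | (3S)-N-methoxy-N,3,7-trimethyloct-6-enamide | CON(C)C(=O)C[C@@H](C)CCC=C(C)C | intermediate
5 | (3S)-N-methoxy-N,3-dimethyl-6-oxohexanamide (aldehyde) | CON(C)C(=O)C[C@@H](C)CCC=O | intermediate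
6 | (3S)-6-hydroxy-N-methoxy-N,3-dimethylhexanamide | CON(C)C(=O)C[C@@H](C)CCCO | intermediate
7 | (3S)-6-[(tert-butyldiphenylsilyl)oxy]-N-methoxy-N,3-dimethylhexanamide | CON(C)C(=O)C[C@@H](C)CCCO[Si](c1ccccc1)(c1ccccc1)C(C)(C)C | intermediate
8 | (3S)-2-acetyl-6-[(tert-butyldiphenylsilyl)oxy]-N-methoxy-N,3-dimethylhexanamide (both C2 epimers) | CON(C)C(=O)C(C(C)=O)[C@@H](C)CCCO[Si](c1ccccc1)(c1ccccc1)C(C)(C)C | intermediate
9 | (2Z,4S)-7-[(tert-butyldiphenylsilyl)oxy]-3-[methoxy(methyl)carbamoyl]-4-methylhept-2-en-2-yl trifluoromethanesulfonate | CON(C)C(=O)/C(=C(/C)OS(=O)(=O)C(F)(F)F)[C@@H](C)CCCO[Si](c1ccccc1)(c1ccccc1)C(C)(C)C | intermediate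
10 | (1,3-dioxolan-2-ylmethyl)zinc bromide | Br[Zn]CC1OCCO1 | starting material
11 | (2Z)-4-(1,3-dioxolan-2-yl)-N-methoxy-N,3-dimethyl-2-[(2S)-5-[(tert-butyldiphenylsilyl)oxy]pentan-2-yl]but-2-enamide | CON(C)C(=O)/C(=C(/C)CC1OCCO1)[C@@H](C)CCCO[Si](c1ccccc1)(c1ccccc1)C(C)(C)C | intermediate
12 | ethynylmagnesium bromide | C#C[Mg]Br | starting material
13 | (4Z)-6-(1,3-dioxolan-2-yl)-5-methyl-4-[(2S)-5-[(tert-butyldiphenylsilyl)oxy]pentan-2-yl]hex-4-en-1-yn-3-one | C#CC(=O)/C(=C(/C)CC1OCCO1)[C@@H](C)CCCO[Si](c1ccccc1)(c1ccccc1)C(C)(C)C | intermediate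
14 | (3S,4Z)-6-(1,3-dioxolan-2-yl)-5-methyl-4-[(2S)-5-[(tert-butyldiphenylsilyl)oxy]pentan-2-yl]hex-4-en-1-yn-3-ol | C#C[C@H](O)/C(=C(/C)CC1OCCO1)[C@@H](C)CCCO[Si](c1ccccc1)(c1ccccc1)C(C)(C)C | intermediate
15 | (3S,4Z)-3-[(tert-butyldimethylsilyl)oxy]-6-(1,3-dioxolan-2-yl)-5-methyl-4-[(2S)-5-[(tert-butyldiphenylsilyl)oxy]pentan-2-yl]hex-4-en-1-yne | C#C[C@H](O[Si](C)(C)C(C)(C)C)/C(=C(/C)CC1OCCO1)[C@@H](C)CCCO[Si](c1ccccc1)(c1ccccc1)C(C)(C)C | intermediate
16 | (4S,5Z)-4-[(tert-butyldimethylsilyl)oxy]-7-(1,3-dioxolan-2-yl)-6-methyl-N,N-di(propan-2-yl)-5-[(2S)-5-[(tert-butyldiphenylsilyl)oxy]pentan-2-yl]hept-5-en-2-yn-1-amine (propargylic amine) | CC(C)N(C(C)C)CC#C[C@H](O[Si](C)(C)C(C)(C)C)/C(=C(/C)CC1OCCO1)[C@@H](C)CCCO[Si](c1ccccc1)(c1ccccc1)C(C)(C)C | intermediate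
17 | 2-[(2Z,4S)-4-[(tert-butyldimethylsilyl)oxy]-2-methyl-3-[(2S)-5-[(tert-butyldiphenylsilyl)oxy]pentan-2-yl]hepta-2,5,6-trien-1-yl]-1,3-dioxolane | C=C=C[C@H](O[Si](C)(C)C(C)(C)C)/C(=C(/C)CC1OCCO1)[C@@H](C)CCCO[Si](c1ccccc1)(c1ccccc1)C(C)(C)C | intermediate
18 | (3Z,5S)-5-[(tert-butyldimethylsilyl)oxy]-3-methyl-4-[(2S)-5-[(tert-butyldiphenylsilyl)oxy]pentan-2-yl]octa-3,6,7-trienal | C=C=C[C@H](O[Si](C)(C)C(C)(C)C)/C(=C(/C)CC=O)[C@@H](C)CCCO[Si](c1ccccc1)(c1ccccc1)C(C)(C)C | intermediate
19 | (3aR,4S,7aR)-4-[(tert-butyldimethylsilyl)oxy]-5-[(2S)-5-[(tert-butyldiphenylsilyl)oxy]pentan-2-yl]-6-methyl-3-methylidene-3a,4,7,7a-tetrahydro-1-benzofuran-2(3H)-one | C=C1C(=O)O[C@@H]2CC(C)=C([C@@H](C)CCCO[Si](c3ccccc3)(c3ccccc3)C(C)(C)C)[C@@H](O[Si](C)(C)C(C)(C)C)[C@H]12 | intermediate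
20 | (3aS,4S,7aR)-4-hydroxy-5-[(2S)-5-[(tert-butyldiphenylsilyl)oxy]pentan-2-yl]-6-methyl-3-methylidene-3a,4,7,7a-tetrahydro-1-benzofuran-2(3H)-one | C=C1C(=O)O[C@@H]2CC(C)=C([C@@H](C)CCCO[Si](c3ccccc3)(c3ccccc3)C(C)(C)C)[C@@H](O)[C@H]12 | intermediate
21 | (3aR,7aR)-5-[(2S)-5-[(tert-butyldiphenylsilyl)oxy]pentan-2-yl]-6-methyl-3-methylidene-3,3a,7,7a-tetrahydro-1-benzofuran-2,4-dione | C=C1C(=O)O[C@@H]2CC(C)=C([C@@H](C)CCCO[Si](c3ccccc3)(c3ccccc3)C(C)(C)C)C(=O)[C@H]12 | intermediate
22 | (3aS,4R,7aR)-4-hydroxy-5-[(2S)-5-[(tert-butyldiphenylsilyl)oxy]pentan-2-yl]-6-methyl-3-methylidene-3a,4,7,7a-tetrahydro-1-benzofuran-2(3H)-one | C=C1C(=O)O[C@@H]2CC(C)=C([C@@H](C)CCCO[Si](c3ccccc3)(c3ccccc3)C(C)(C)C)[C@H](O)[C@H]12 | intermediate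
23 | (2R)-2-methylbutanoic acid | CC[C@@H](C)C(=O)O | starting material
24 | (3aR,4R,7aR)-5-[(2S)-5-[(tert-butyldiphenylsilyl)oxy]pentan-2-yl]-6-methyl-3-methylidene-2-oxo-2,3,3a,4,7,7a-hexahydro-1-benzofuran-4-yl (2R)-2-methylbutanoate | C=C1C(=O)O[C@@H]2CC(C)=C([C@@H](C)CCCO[Si](c3ccccc3)(c3ccccc3)C(C)(C)C)[C@H](OC(=O)[C@H](C)CC)[C@H]12 | intermediate
25 | (3aR,4R,7aR)-5-[(2S)-5-hydroxypentan-2-yl]-6-methyl-3-methylidene-2-oxo-2,3,3a,4,7,7a-hexahydro-1-benzofuran-4-yl (2R)-2-methylbutanoate | C=C1C(=O)O[C@@H]2CC(C)=C([C@@H](C)CCCO)[C@H](OC(=O)[C@H](C)CC)[C@H]12 | target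

**Step count and risks**

Total step count: 17. Longest linear sequence: 17 steps (from 1).

Steps most likely to fail:

Step 12. The β,γ-unsaturated aldehyde may isomerize into conjugation or lose CO on ruthenium before it cyclizes, the terminal allene π bond may react instead of the internal one, or the silyl ether may direct the ring closure less cleanly than expected. The fallback sets out from 15 and comes back at 19, and replaces the cyclocarbonylation by a Barbier-type lactone annulation. Alkyne 15 is deprotonated with n-BuLi and acylated with methyl chloroformate to the methyl ynoate F1. Hydroalumination with DIBAL-H/HMPA and trapping of the α-aluminoacrylate with formaldehyde gives the 2-(hydroxymethyl)dienoate F2, and CBr4/PPh3 turns it into the allylic bromide F3. Pyridinium p-toluenesulfonate in wet acetone frees the aldehyde to give the bromo aldehyde F4. CrCl2 in THF/DMF at high dilution then forms the allylchromium species, which adds through its γ-carbon to the aldehyde (Nozaki–Hiyama–Kishi-type allylation) and lactonizes in the flask to 19; the cis ring fusion is the usual outcome of such annulations and the silyl ether should again hold the new bond anti.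

Step 14 (with step 15). The enone carries the lactone oxygen β to the ketone, so β-elimination followed by aromatization, or migration of the exocyclic double bond into the ring, may destroy it before it is reduced; hydride delivery from the wrong face in step 15 would also return 20. The fallback sets out from 20 and comes back at 24 and makes no new compound: Mitsunobu esterification of 20 with 23 (PPh3, diisopropyl azodicarboxylate, toluene, 0 °C) would install the ester with inversion at C4 in one step, with ionization of the allylic alcohol (SN1 or SN2' leakage) as the point to watch.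

Step 8. The catalyst may not tell the two unsaturated ketone substituents apart well enough, which would erode the relay center and with it the configuration of both ring-fusion carbons, or borane may add to the ynone. The fallback sets out from 11 and comes back at 14. DIBAL-H at −78 °C reduces the Weinreb amide to the enal F5. A catalytic asymmetric alkynylation with trimethylsilylacetylene (Et2Zn, Ti(OiPr)4, the BINOL enantiomer that gives the 3R carbinol) gives the silylated propargylic alcohol F6. K2CO3 in MeOH removes the C-silyl group to give 14.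

Further compounds
F1 | step 12 | methyl (4S,5Z)-4-[(tert-butyldimethylsilyl)oxy]-7-(1,3-dioxolan-2-yl)-6-methyl-5-[(2S)-5-[(tert-butyldiphenylsilyl)oxy]pentan-2-yl]hept-5-en-2-ynoate (methyl ynoate) | COC(=O)C#C[C@H](O[Si](C)(C)C(C)(C)C)/C(=C(/C)CC1OCCO1)[C@@H](C)CCCO[Si](c1ccccc1)(c1ccccc1)C(C)(C)C
F2 | step 12 | methyl (2Z,4S,5Z)-4-[(tert-butyldimethylsilyl)oxy]-7-(1,3-dioxolan-2-yl)-2-(hydroxymethyl)-6-methyl-5-[(2S)-5-[(tert-butyldiphenylsilyl)oxy]pentan-2-yl]hepta-2,5-dienoate (2-(hydroxymethyl)dienoate) | COC(=O)/C(CO)=C\[C@H](O[Si](C)(C)C(C)(C)C)/C(=C(/C)CC1OCCO1)[C@@H](C)CCCO[Si](c1ccccc1)(c1ccccc1)C(C)(C)C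
F3 | step 12 | methyl (2E,4S,5Z)-2-(bromomethyl)-4-[(tert-butyldimethylsilyl)oxy]-7-(1,3-dioxolan-2-yl)-6-methyl-5-[(2S)-5-[(tert-butyldiphenylsilyl)oxy]pentan-2-yl]hepta-2,5-dienoate (allylic bromide) | COC(=O)/C(CBr)=C\[C@H](O[Si](C)(C)C(C)(C)C)/C(=C(/C)CC1OCCO1)[C@@H](C)CCCO[Si](c1ccccc1)(c1ccccc1)C(C)(C)C
F4 | step 12 | methyl (2E,4S,5Z)-2-(bromomethyl)-4-[(tert-butyldimethylsilyl)oxy]-6-methyl-8-oxo-5-[(2S)-5-[(tert-butyldiphenylsilyl)oxy]pentan-2-yl]octa-2,5-dienoate (bromo aldehyde) | COC(=O)/C(CBr)=C\[C@H](O[Si](C)(C)C(C)(C)C)/C(=C(/C)CC=O)[C@@H](C)CCCO[Si](c1ccccc1)(c1ccccc1)C(C)(C)C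
F0 | step 14 | none | none
F5 | step 8 | (2Z)-4-(1,3-dioxolan-2-yl)-3-methyl-2-[(2S)-5-[(tert-butyldiphenylsilyl)oxy]pentan-2-yl]but-2-enal (enal) | O=C/C(=C(/C)CC1OCCO1)[C@@H](C)CCCO[Si](c1ccccc1)(c1ccccc1)C(C)(C)C
F6 | step 8 | (3R,4Z)-6-(1,3-dioxolan-2-yl)-5-methyl-4-[(2S)-5-[(tert-butyldiphenylsilyl)oxy]pentan-2-yl]-1-(trimethylsilyl)hex-4-en-1-yn-3-ol (silylated propargylic alcohol) | C[Si](C)(C)C#C[C@H](O)/C(=C(/C)CC1OCCO1)[C@@H](C)CCCO[Si](c1ccccc1)(c1ccccc1)C(C)(C)C
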